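**Strategy.** The trimer is cut at the interflavan bond between C4 of the central epicatechin unit and C8 of the terminal epicatechin unit. The key step is a stereoconvergent SN1 Friedel–Crafts arylation: a benzyl-protected epiafzelechin-(4β→8)-epicatechin dimer bearing a 2-ethoxyethoxy group at C4 of its lower unit (either C4 epimer) is ionised to one planar benzylic cation, stabilised by the three oxygen donors (O1, 5-O, 7-O) of that unit's ring A, and captured by C8 of the electron-rich ring A of tetra-O-benzylepicatechin on the face anti to the cis C2-aryl and C3-hydroxyl groups. This forges the second interflavan bond and the 4β stereocentre at once; hydrogenolysis then releases all eleven phenols.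

Key step: step 6

Assumption: (−)-epicatechin and (−)-epiafzelechin, both natural (2R,3R) flavan-3-ols sold as catalogue compounds, serve as the chiral starting materials; the C4 2-ethoxyethyl ethers are drawn as the expected 4β epimers.

Step 1
Reactants: 1 (−)-epicatechin
Product: 2 5,7,3',4'-tetra-O-benzyl-(−)-epicatechin
Conditions: BnBr (4.4 equiv), K2CO3, DMF, 0 °C to rt, argon
Reagents that add atoms: benzyl bromide BrCc1ccccc1
Why: Williamson ether synthesis in which K2CO3 ionises only the four phenols, which are O-benzylated, while the secondary C3 hydroxyl stays free and no stereocentre is touched (argon and low temperature suppress base-induced C2 epimerisation).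

Step 2
Reactants: 3 (−)-epiafzelechin
Product: 4 5,7,4'-tri-O-benzyl-(−)-epiafzelechin
Conditions: BnBr (3.3 equiv), K2CO3, DMF, 0 °C to rt, argon
Reagents that add atoms: benzyl bromide BrCc1ccccc1
Why: Williamson ether synthesis of the three phenols under the same mild conditions, leaving the C3 hydroxyl free and the C2 and C3 stereocentres unchanged.

Step 3
Reactants: 4 5,7,4'-tri-O-benzyl-(−)-epiafzelechin
Product: 5 4β-(2-ethoxyethoxy)-5,7,4'-tri-O-benzylepiafzelechin
Conditions: DDQ (1.5 equiv), HOCH2CH2OEt (4 equiv), CH2Cl2, rt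
Reagents that add atoms: 2-ethoxyethanol CCOCCO
Why: Oxidative benzylic etherification by DDQ hydride abstraction at the C4 methylene, which is activated by O1, 5-OBn and 7-OBn of ring A; the cation should be trapped by the alcohol on the face opposite the cis C2 aryl and C3 hydroxyl groups to give the 4β (3,4-trans) ether, whose C4 configuration is erased again on ionisation in step 4.

Step 4
Reactants: 5 4β-(2-ethoxyethoxy)-5,7,4'-tri-O-benzylepiafzelechin; 2 5,7,3',4'-tetra-O-benzyl-(−)-epicatechin (4 equiv, excess recovered)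
Product: 6 5,7,4'-tri-O-benzylepiafzelechin-(4β→8)-5,7,3',4'-tetra-O-benzylepicatechin
Conditions: Me3SiOTf (0.2 equiv), CH2Cl2, −78 °C; then Et3N
Reagents that add atoms: none
Why: Lewis-acid-catalysed SN1 Friedel–Crafts alkylation in which the flavan-4-yl cation from 5 is attacked by C8 of ring A of 2 from the β face, anti to the cis C2 aryl and C3 hydroxyl groups, setting C4 of the epiafzelechin unit as 4β (3,4-trans), while the excess of 2 outcompetes self-condensation of 5.

Step 5
Reactants: 6 5,7,4'-tri-O-benzylepiafzelechin-(4β→8)-5,7,3',4'-tetra-O-benzylepicatechin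
Product: 7 dimer 6 carrying a 4β-(2-ethoxyethoxy) group on C4 of its epicatechin unit
Conditions: DDQ (1.5 equiv), HOCH2CH2OEt (4 equiv), CH2Cl2, rt
Reagents that add atoms: 2-ethoxyethanol CCOCCO
Why: Oxidative benzylic etherification by DDQ hydride abstraction, expected to be site-selective for the only benzylic methylene (C4 of the epicatechin unit) because the other doubly activated C–H, C4 of the epiafzelechin unit, is tertiary and shielded between two ortho-disubstituted aryl rings; the alcohol should add trans to the C3 hydroxyl, and either C4 epimer serves in step 6.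

Step 6
Reactants: 7 dimer carrying the 4β-(2-ethoxyethoxy) group; 2 5,7,3',4'-tetra-O-benzyl-(−)-epicatechin (4 equiv, excess recovered)
Product: 8 undeca-O-benzyl epiafzelechin-(4β→8)-epicatechin-(4β→8)-epicatechin
Conditions: Me3SiOTf (0.2 equiv), CH2Cl2, −78 °C; then Et3N
Reagents that add atoms: none
Why: Me3SiOTf ionises the benzylic C4 ether of 7 (SN1) to a planar flavan-4-yl cation delocalised as ortho- and para-quinone methide oxocarbenium forms over O1, 5-OBn and 7-OBn of ring A of the lower unit, and C8 of ring A of 2 attacks it in a Friedel–Crafts alkylation with loss of a proton. The closest known reaction type is the Lewis-acid-catalysed condensation of 4-alkoxyflavan-3-ols with flavan-3-ol nucleophiles used for oligomeric proanthocyanidins. No ring is closed. The new stereocentre, C4 of the central unit, is set by substrate control: the C2 aryl group and the C3 hydroxyl both lie on the α face of the half-chair cation, so the arene should enter from the β face (3,4-trans), and because the same cation arises from both C4 epimers of 7 the step is stereoconvergent. The step needs C8 over C6 regioselectivity in 2, secured because C8 is flanked by one benzyloxy group and the ring oxygen whereas C6 lies between two benzyloxy groups, and it needs cross-coupling over self-condensation of 7 through C8 of its epiafzelechin unit, secured by the fourfold excess of 2 at −78 °C. The existing interflavan bond and the benzyl ethers should be inert to catalytic Me3SiOTf at this temperature.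

Step 7
Reactants: 8 undeca-O-benzyl epiafzelechin-(4β→8)-epicatechin-(4β→8)-epicatechin
Product: 9 epiafzelechin-(4β→8)-epicatechin-(4β→8)-epicatechin (target)
Conditions: H2 (1 atm), Pd(OH)2/C, THF/MeOH/H2O, rt; filtration, Sephadex LH-20, lyophilisation
Reagents that add atoms: none
Why: Catalytic hydrogenolysis of the eleven aryl benzyl ethers under neutral conditions, which should leave the interflavan C–C bonds, the ring C ethers and all eight stereocentres untouched.

**Compound list**

1 | (−)-epicatechin, (2R,3R)-2-(3,4-dihydroxyphenyl)chromane-3,5,7-triol | Oc1cc(O)c2c(c1)O[C@H](c1ccc(O)c(O)c1)[C@H](O)C2 | starting material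
2 | 5,7,3',4'-tetra-O-benzyl-(−)-epicatechin, (2R,3R)-5,7-bis(benzyloxy)-2-[3,4-bis(benzyloxy)phenyl]chroman-3-ol | C(c1ccccc1)Oc1cc(OCc2ccccc2)c2c(c1)O[C@H](c1ccc(OCc3ccccc3)c(OCc3ccccc3)c1)[C@H](O)C2 | intermediate
3 | (−)-epiafzelechin, (2R,3R)-2-(4-hydroxyphenyl)chromane-3,5,7-triol | Oc1ccc([C@H]2Oc3cc(O)cc(O)c3C[C@H]2O)cc1 | starting material
4 | 5,7,4'-tri-O-benzyl-(−)-epiafzelechin, (2R,3R)-5,7-bis(benzyloxy)-2-[4-(benzyloxy)phenyl]chroman-3-ol | C(c1ccccc1)Oc1ccc([C@H]2Oc3cc(OCc4ccccc4)cc(OCc4ccccc4)c3C[C@H]2O)cc1 | intermediate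
5 | 4β-(2-ethoxyethoxy)-5,7,4'-tri-O-benzylepiafzelechin (2R,3R; C4 ether trans to the 3-OH) | C(c1ccccc1)Oc1ccc([C@H]2Oc3cc(OCc4ccccc4)cc(OCc4ccccc4)c3[C@H](OCCOCC)[C@H]2O)cc1 | intermediate
6 | 5,7,4'-tri-O-benzylepiafzelechin-(4β→8)-5,7,3',4'-tetra-O-benzylepicatechin (both units 2R,3R-cis; interflavan bond trans to the upper 3-OH) | C(c1ccccc1)Oc1ccc([C@H]2Oc3cc(OCc4ccccc4)cc(OCc4ccccc4)c3[C@H](c3c(OCc4ccccc4)cc(OCc4ccccc4)c4c3O[C@H](c3ccc(OCc5ccccc5)c(OCc5ccccc5)c3)[C@H](O)C4)[C@H]2O)cc1 | intermediate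
7 | dimer 6 with a 4β-(2-ethoxyethoxy) group (trans to the 3-OH) on C4 of its epicatechin unit | C(c1ccccc1)Oc1ccc([C@H]2Oc3cc(OCc4ccccc4)cc(OCc4ccccc4)c3[C@H](c3c(OCc4ccccc4)cc(OCc4ccccc4)c4c3O[C@H](c3ccc(OCc5ccccc5)c(OCc5ccccc5)c3)[C@H](O)[C@H]4OCCOCC)[C@H]2O)cc1 | intermediate
8 | undeca-O-benzyl epiafzelechin-(4β→8)-epicatechin-(4β→8)-epicatechin (all phenols benzylated, three C3 hydroxyls free) | C(c1ccccc1)Oc1ccc([C@H]2Oc3cc(OCc4ccccc4)cc(OCc4ccccc4)c3[C@H](c3c(OCc4ccccc4)cc(OCc4ccccc4)c4c3O[C@H](c3ccc(OCc5ccccc5)c(OCc5ccccc5)c3)[C@H](O)[C@H]4c3c(OCc5ccccc5)cc(OCc5ccccc5)c5c3O[C@H](c3ccc(OCc6ccccc6)c(OCc6ccccc6)c3)[C@H](O)C5)[C@H]2O)cc1 | intermediate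
9 | epiafzelechin-(4β→8)-epicatechin-(4β→8)-epicatechin | Oc1ccc([C@H]2Oc3cc(O)cc(O)c3[C@H](c3c(O)cc(O)c4c3O[C@H](c3ccc(O)c(O)c3)[C@H](O)[C@H]4c3c(O)cc(O)c4c3O[C@H](c3ccc(O)c(O)c3)[C@H](O)C4)[C@H]2O)cc1 | target

**Step count and risks**

Total steps: 7. Longest linear sequence: 6 steps (3 → 4 → 5 → 6 → 7 → 8 → 9).

Steps most likely to fail:

1. Step 6 (key step). The dimeric cation may be captured by C8 of the epiafzelechin unit of a second molecule of 7 instead of by 2, and the acid may scramble the existing interflavan bond, so that oligomer mixtures form. The fallback blocks that position with a bromine cap and sets out from 4. NBS in CH2Cl2 at −78 °C should brominate C8 selectively to give 8-bromo-5,7,4'-tri-O-benzylepiafzelechin F1. DDQ and 2-ethoxyethanol give its 4β-(2-ethoxyethoxy) ether F2. Me3SiOTf-catalysed coupling with 2 gives the 8-bromo dimer F3, and DDQ with 2-ethoxyethanol gives the 8-bromo dimeric 4β-(2-ethoxyethoxy) ether F4. Because F4 cannot self-condense at C8, it can be coupled with a small excess of 2 under Me3SiOTf to the 8-bromo undeca-O-benzyl trimer F5. Hydrogenolysis over Pd(OH)2/C with Et3N then removes the bromine together with the benzyl groups, and the sequence comes back to the route at 9.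

2. Step 5. DDQ may abstract hydride at the wrong benzylic site (a C2–H or the tertiary C4–H of the upper unit) or over-oxidise the dimer. The fallback installs the leaving group on the monomer before dimerisation, using orthogonal activation, and sets out from 2 and 5. DDQ and 2-ethoxyethanol convert 2 into 4β-(2-ethoxyethoxy)-5,7,3',4'-tetra-O-benzylepicatechin F6. Exchange with 2,6-dimethylbenzenethiol under BF3·OEt2 at −78 °C gives the 4β-(2,6-dimethylphenylthio) derivative F7. The hard Lewis acid BF3·OEt2 should then ionise the ether of 5 but not the thioether, so that excess F7 reacts through its C8 to give the dimeric 4β-thioether F8. Thiophilic activation of F8 with AgBF4 in THF at 0 °C in the presence of 2 forms the same C4–C8 bond, and the sequence comes back to the route at 8.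

3. Step 7. Cleavage of eleven benzyl ethers may stall as the polyphenol precipitates on the catalyst, and the free product may be lost by air oxidation during purification. The fallback isolates the product as a stable derivative and sets out from 8. Hydrogenolysis over Pd(OH)2/C is followed, without isolation of the polyphenol, by Ac2O and pyridine to give the tetradeca-O-acetate F9, which can be purified on silica gel. Methanolysis with catalytic NaOMe in degassed MeOH at 0 °C, neutralised with acidic resin, comes back to the route at 9.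

Further compounds
F1 | step 6 | 8-bromo-5,7,4'-tri-O-benzylepiafzelechin | C(c1ccccc1)Oc1ccc([C@H]2Oc3c(Br)c(OCc4ccccc4)cc(OCc4ccccc4)c3C[C@H]2O)cc1
F2 | step 6 | 8-bromo-4β-(2-ethoxyethoxy)-5,7,4'-tri-O-benzylepiafzelechin | C(c1ccccc1)Oc1ccc([C@H]2Oc3c(Br)c(OCc4ccccc4)cc(OCc4ccccc4)c3[C@H](OCCOCC)[C@H]2O)cc1
F3 | step 6 | 8-bromo-5,7,4'-tri-O-benzylepiafzelechin-(4β→8)-5,7,3',4'-tetra-O-benzylepicatechin | C(c1ccccc1)Oc1ccc([C@H]2Oc3c(Br)c(OCc4ccccc4)cc(OCc4ccccc4)c3[C@H](c3c(OCc4ccccc4)cc(OCc4ccccc4)c4c3O[C@H](c3ccc(OCc5ccccc5)c(OCc5ccccc5)c3)[C@H](O)C4)[C@H]2O)cc1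
F4 | step 6 | dimer F3 with a 4β-(2-ethoxyethoxy) group on C4 of its epicatechin unit | C(c1ccccc1)Oc1ccc([C@H]2Oc3c(Br)c(OCc4ccccc4)cc(OCc4ccccc4)c3[C@H](c3c(OCc4ccccc4)cc(OCc4ccccc4)c4c3O[C@H](c3ccc(OCc5ccccc5)c(OCc5ccccc5)c3)[C@H](O)[C@H]4OCCOCC)[C@H]2O)cc1
F5 | step 6 | undeca-O-benzyl trimer 8 with bromine at C8 of its epiafzelechin unit | C(c1ccccc1)Oc1ccc([C@H]2Oc3c(Br)c(OCc4ccccc4)cc(OCc4ccccc4)c3[C@H](c3c(OCc4ccccc4)cc(OCc4ccccc4)c4c3O[C@H](c3ccc(OCc5ccccc5)c(OCc5ccccc5)c3)[C@H](O)[C@H]4c3c(OCc5ccccc5)cc(OCc5ccccc5)c5c3O[C@H](c3ccc(OCc6ccccc6)c(OCc6ccccc6)c3)[C@H](O)C5)[C@H]2O)cc1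
F6 | step 5 | 4β-(2-ethoxyethoxy)-5,7,3',4'-tetra-O-benzylepicatechin | C(c1ccccc1)Oc1cc(OCc2ccccc2)c2c(c1)O[C@H](c1ccc(OCc3ccccc3)c(OCc3ccccc3)c1)[C@H](O)[C@H]2OCCOCC
F7 | step 5 | 4β-(2,6-dimethylphenylthio)-5,7,3',4'-tetra-O-benzylepicatechin | C(c1ccccc1)Oc1cc(OCc2ccccc2)c2c(c1)O[C@H](c1ccc(OCc3ccccc3)c(OCc3ccccc3)c1)[C@H](O)[C@H]2Sc1c(C)cccc1C
F8 | step 5 | 5,7,4'-tri-O-benzylepiafzelechin-(4β→8)-4β-(2,6-dimethylphenylthio)-5,7,3',4'-tetra-O-benzylepicatechin | C(c1ccccc1)Oc1ccc([C@H]2Oc3cc(OCc4ccccc4)cc(OCc4ccccc4)c3[C@H](c3c(OCc4ccccc4)cc(OCc4ccccc4)c4c3O[C@H](c3ccc(OCc5ccccc5)c(OCc5ccccc5)c3)[C@H](O)[C@H]4Sc3c(C)cccc3C)[C@H]2O)cc1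
F9 | step 7 | tetradeca-O-acetyl epiafzelechin-(4β→8)-epicatechin-(4β→8)-epicatechin | CC(=O)Oc1ccc([C@H]2Oc3cc(OC(C)=O)cc(OC(C)=O)c3[C@H](c3c(OC(C)=O)cc(OC(C)=O)c4c3O[C@H](c3ccc(OC(C)=O)c(OC(C)=O)c3)[C@H](OC(C)=O)[C@H]4c3c(OC(C)=O)cc(OC(C)=O)c4c3O[C@H](c3ccc(OC(C)=O)c(OC(C)=O)c3)[C@H](OC(C)=O)C4)[C@H]2OC(C)=O)cc1
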